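The charge is 41 mM of solid substrate against 41.0 mM of protic impurity, mole for mole, so I keep one ledger of the solid substrate at each temperature.

    starting material ⇌ target (K1 = 2.4, k1 = 13 h⁻¹, Ea1 = 75.0 kJ mol⁻¹, ΔH1 = −30.0 kJ mol⁻¹)
    starting material ⇌ isomer of the product (K2 = 2.3, k2 = 5.3 h⁻¹, Ea2 = 89.0 kJ mol⁻¹, ΔH2 = −72.0 kJ mol⁻¹)
    starting material + protic impurity → quenched substrate (k3 = 45 M⁻¹ h⁻¹, Ea3 = 46.0 kJ mol⁻¹)
    solid substrate ⇌ starting material, rate k4*(cs4 - [starting material]) while solid is left; crystals form when [starting material] > cs4 (cs4 = 6.0 mM, k4 = 2.6 h⁻¹)
    (constants at 5 °C)

| flask | solid substrate | protic impurity | temperature | time |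
|---|---|---|---|---|
| theta | 41 mM | 41.0 mM | 25 °C | 5.0 h |
| zeta | 41 mM | 41.0 mM | 5 °C | 5.0 h |
| eta | 41 mM | 41.0 mM | −15 °C | 5.0 h |

- solid substrate is a solid; its amount is given per volume of the solution
- all constants are for 5 °C and move with temperature by the activation energies and enthalpies
- at the start none of the solid substrate is in solution
- what has only dissolved of solid substrate counts as not reacted

- the flask with the highest amount of target, in percent of the solid substrate charged ("all alike" if they lie within 1.5 percentage points) (theta / zeta / eta / all alike)
- final target, as a percentage of the solid substrate charged, in theta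
- final target, as a percentage of the solid substrate charged, in zeta
- final target, as a percentage of the solid substrate charged, in eta

**Balance ratio.** I carry one number per flask: the balance ratio, the [target]/[starting material] at which the step to target stands still. It equals that step's equilibrium constant at the flask's temperature: 1.01 in theta, 2.4 in zeta, and in eta 6.56.

**Warm ledgers.** Substrate enters at the dissolution coefficient times the gap below solubility. It leaves for good by the quench, pseudo-first-order at full impurity: 1.85 h⁻¹ in zeta, 7.01 h⁻¹ in theta. In zeta the step to target relaxes at 18.4 h⁻¹, faster than that quench, so I put target at its balance ratio. I do the same in theta, since from the coldest flask to the hottest, heat speeds that step more than the quench.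

While solid lasts, I reckon that feed meets quench at a standing [starting material] of 3.51 mM in zeta and 1.62 mM in theta. Times the balance ratio, I reckon target at 20.5% in zeta and 3.98% in theta. My reversible entries together hold 48.8% in zeta and 9.07% in theta; I book the rest as quenched or still solid. As impurity is used, the quench slows, so I take both targets as low.

**Cold ledger.** In eta the quench is 0.395 h⁻¹, and the forward steps are 1.05 h⁻¹ to target and 0.269 h⁻¹ to isomer of the product. Target therefore takes 61.3% of these forward flows. I reckon standing [starting material] at 3.61 mM, so feed at 6.21 mM h⁻¹, and 31.0 mM dissolved in 5.0 h, less than the charge. My books close at 41.0% target, 10.5% isomer of the product, 15.4% quenched, 8.80% free and 24.3% solid. I ignored target's return, so this target is high, but my order is still eta, zeta, theta.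

**Forecast, result.** The forecast says eta, with 7.5%, 21% and 34% for theta, zeta and eta: “the coldest flask wins even with solid left over”. The simulation gives eta, with 5.88%, 22.6% and 33.7%: theta and zeta stand above my 3.98% and 20.5% , and eta below my 41.0%.

**Twelve hours.** At 5.00 h, flask eta holds target 33.7% over starting material 10.2%, a ratio of 3.30, below its balance ratio of 6.56, so target is still being made net. The neighbour, the same flask left until 12.0 h, reads target 39.8% over starting material 4.29%, a ratio of 9.28, above balance, so that step now runs net backwards. Isomer of the product stands at 24.2% there, and by 50.0 h flask eta holds 10.6% target.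

All constants were chosen freely; no experiment stands behind them.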